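**Retrosynthetic overview**
1. Target 19 (all-cis) ⇐ hexabenzyl indene 18: one H2/Pd operation adds H2 syn across C1=C2 on the face opposite the C3 aryl group (sets C1 and C2 from C3) and removes all six benzyl ethers.
2. 18 ⇐ keto-alkyne 16 by intramolecular alkyne–carbonyl metathesis ([2+2] cycloaddition to an oxetene, then 4π ring opening): this closes the five-membered ring and creates the aroyl ketone.
3. 16 ⇐ ozonolysis of 14 ⇐ O-benzylation of 13 ⇐ aromatic Claisen rearrangement of aryl allyl ether 11, which forms the C3–C3a bond and transfers the C–O stereocentre to C3.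
4. 11 ⇐ Mitsunobu union (inversion) of alkynylphenol 10 with allylic alcohol 7; 7 ⇐ (S)-but-3-yn-2-ol by Sonogashira coupling and hydroxyl-directed arylmagnesiation; 10 ⇐ Sonogashira coupling.
5. Ring order: all benzene rings are bought; ring A (the resorcinol ring) comes from 8, and the cyclopentene ring is closed in step 8 and saturated in step 9.

Assumption: the SMILES is read literally; it encodes the all-cis (1R,2R,3R) indane, and that isomer is what the route delivers (3-(benzyloxy)-5-bromophenol is taken as a catalogue compound).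

**Step 1**
Reactants: 1 (S)-but-3-yn-2-ol; 2 1-(benzyloxy)-4-iodobenzene
Product: 3 (2S)-4-[4-(benzyloxy)phenyl]but-3-yn-2-ol
Conditions: Pd(PPh3)2Cl2 (2 mol %), CuI (4 mol %), Et3N, THF, rt
Reagents that add atoms: none
Why: Sonogashira coupling of a terminal alkyne with an aryl iodide runs at room temperature and does not touch the carbinol stereocentre bought in 1.

**Step 2**
Reactants: 3 (2S)-4-[4-(benzyloxy)phenyl]but-3-yn-2-ol; 4 1,3-bis(benzyloxy)-5-bromobenzene
Product: 7 (2S,3E)-3-[3,5-bis(benzyloxy)phenyl]-4-[4-(benzyloxy)phenyl]but-3-en-2-ol, via arylmagnesium bromide 5 (not isolated), via cyclic alkenylmagnesium alkoxide 6 (not isolated)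
Conditions: Mg turnings, THF, 45 °C (4 to 5, 3 equiv); add 3, PhMe, 90 °C, 16 h; H2O, 0 °C
Reagents that add atoms: none
Why: Hydroxyl-directed anti-carbomagnesiation of a propargylic alkoxide (Duboudin/Fallis type) puts the aryl group on the proximal alkyne carbon and Mg on the distal one through a five-membered chelate, so protonation gives one alkene isomer (the two aryl groups cis) with the stereocentre untouched.

**Step 3**
Reactants: 8 3-(benzyloxy)-5-bromophenol; 9 1-(benzyloxy)-4-ethynylbenzene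
Product: 10 3-(benzyloxy)-5-{[4-(benzyloxy)phenyl]ethynyl}phenol
Conditions: Pd(PPh3)2Cl2 (5 mol %), CuI (5 mol %), Et3N, DMF, 80 °C
Reagents that add atoms: none
Why: Sonogashira coupling tolerates the free phenol and installs the diarylalkyne that later supplies C1 and the aroyl carbon.

**Step 4**
Reactants: 10 3-(benzyloxy)-5-{[4-(benzyloxy)phenyl]ethynyl}phenol; 7 (2S,3E)-3-[3,5-bis(benzyloxy)phenyl]-4-[4-(benzyloxy)phenyl]but-3-en-2-ol
Product: 11 1-(benzyloxy)-3-{[(2R,3E)-3-[3,5-bis(benzyloxy)phenyl]-4-[4-(benzyloxy)phenyl]but-3-en-2-yl]oxy}-5-{[4-(benzyloxy)phenyl]ethynyl}benzene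
Conditions: PPh3, DIAD, PhMe, 0 °C → rt
Reagents that add atoms: none
Why: Mitsunobu etherification displaces the oxyphosphonium by the phenoxide in an SN2 sense, inverting the carbinol centre (S to R); the non-polar solvent and low temperature are chosen to suppress ionisation of the allylic system.

**Step 5**
Reactants: 11 1-(benzyloxy)-3-{[(2R,3E)-3-[3,5-bis(benzyloxy)phenyl]-4-[4-(benzyloxy)phenyl]but-3-en-2-yl]oxy}-5-{[4-(benzyloxy)phenyl]ethynyl}benzene
Product: 13 5-(benzyloxy)-3-{[4-(benzyloxy)phenyl]ethynyl}-2-{(1S,2Z)-2-[3,5-bis(benzyloxy)phenyl]-1-[4-(benzyloxy)phenyl]but-2-en-1-yl}phenol, via ortho-dienone 12 (not isolated)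
Conditions: PhNEt2, 180 °C, sealed tube, Ar
Reagents that add atoms: none
Why: The aromatic Claisen rearrangement ([3,3]-sigmatropic) goes through a chair transition state with the methyl group pseudo-equatorial, so the C–O stereocentre is relayed suprafacially to the new diarylmethine carbon (future C3); the meta alkynyl group (adjacent-directing) and the meta benzyloxy group (para-directing) both favour the ortho carbon next to the alkyne, and the dienone then tautomerises to the phenol.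

**Step 6**
Reactants: 13 5-(benzyloxy)-3-{[4-(benzyloxy)phenyl]ethynyl}-2-{(1S,2Z)-2-[3,5-bis(benzyloxy)phenyl]-1-[4-(benzyloxy)phenyl]but-2-en-1-yl}phenol
Product: 14 1,5-bis(benzyloxy)-3-{[4-(benzyloxy)phenyl]ethynyl}-2-{(1S,2Z)-2-[3,5-bis(benzyloxy)phenyl]-1-[4-(benzyloxy)phenyl]but-2-en-1-yl}benzene
Conditions: BnBr, K2CO3, DMF, 50 °C
Reagents that add atoms: benzyl bromide BrCc1ccccc1
Why: Williamson etherification masks the phenol, which would otherwise condense with the ketone made in the next step to give a benzofuran; the carbonate base is far too weak to touch the diarylmethine C–H.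

**Step 7**
Reactants: 14 1,5-bis(benzyloxy)-3-{[4-(benzyloxy)phenyl]ethynyl}-2-{(1S,2Z)-2-[3,5-bis(benzyloxy)phenyl]-1-[4-(benzyloxy)phenyl]but-2-en-1-yl}benzene
Product: 16 (2R)-2-[2,4-bis(benzyloxy)-6-{[4-(benzyloxy)phenyl]ethynyl}phenyl]-1-[3,5-bis(benzyloxy)phenyl]-2-[4-(benzyloxy)phenyl]ethan-1-one, via secondary ozonide 15 (not isolated)
Conditions: O3, CH2Cl2, −78 °C (Sudan Red 7B end point); then PPh3, −78 °C → rt
Reagents that add atoms: ozone [O-][O+]=O
Why: Ozonolysis cleaves the trisubstituted alkene much faster than the diarylalkyne or the alkoxyarenes, and the neutral reductive work-up releases the aryl ketone without enolising the adjacent stereocentre.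

**Step 8**
Reactants: 16 (2R)-2-[2,4-bis(benzyloxy)-6-{[4-(benzyloxy)phenyl]ethynyl}phenyl]-1-[3,5-bis(benzyloxy)phenyl]-2-[4-(benzyloxy)phenyl]ethan-1-one
Product: 18 {(1S)-5,7-bis(benzyloxy)-2-[3,5-bis(benzyloxy)phenyl]-1-[4-(benzyloxy)phenyl]-1H-inden-3-yl}[4-(benzyloxy)phenyl]methanone, via fused oxetene 17 (not isolated)
Conditions: AgSbF6 (10 mol %), ClCH2CH2Cl, 50 °C
Reagents that add atoms: none
Why: In this Lewis-acid-catalysed intramolecular alkyne–carbonyl metathesis the activated ketone is attacked by the alkyne carbon attached to ring A (the vinyl cation character at the other carbon is stabilised by the 4-(benzyloxy)phenyl group), a formal [2+2] cycloaddition that closes the five-membered ring, and 4π-electrocyclic opening of the oxetene gives the aroyl-substituted tetrasubstituted alkene without base, so the C3 stereocentre is kept.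

**Step 9**
Reactants: 18 {(1S)-5,7-bis(benzyloxy)-2-[3,5-bis(benzyloxy)phenyl]-1-[4-(benzyloxy)phenyl]-1H-inden-3-yl}[4-(benzyloxy)phenyl]methanone
Product: 19 (4-hydroxyphenyl)[(1R,2R,3R)-2-(3,5-dihydroxyphenyl)-4,6-dihydroxy-3-(4-hydroxyphenyl)-2,3-dihydro-1H-inden-1-yl]methanone
Conditions: H2 (4 atm), Pd(OH)2/C, EtOAc–THF, rt
Reagents that add atoms: none
Why: Heterogeneous catalytic hydrogenation adds H2 syn to the tetrasubstituted enone C=C from the face opposite the C3 aryl group, which places the aroyl, 3,5-dihydroxyphenyl and 4-hydroxyphenyl groups all cis (1R,2R,3R), while hydrogenolysis removes the six benzyl ethers in the same operation.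

**Compound list**
1 | (S)-but-3-yn-2-ol | C[C@H](O)C#C | starting material
2 | 1-(benzyloxy)-4-iodobenzene | Ic1ccc(OCc2ccccc2)cc1 | starting material
3 | (2S)-4-[4-(benzyloxy)phenyl]but-3-yn-2-ol | C[C@H](O)C#Cc1ccc(OCc2ccccc2)cc1 | intermediate
4 | 1,3-bis(benzyloxy)-5-bromobenzene | Brc1cc(OCc2ccccc2)cc(OCc2ccccc2)c1 | starting material
5 | [3,5-bis(benzyloxy)phenyl]magnesium bromide | Br[Mg]c1cc(OCc2ccccc2)cc(OCc2ccccc2)c1 | intermediate (not isolated)
6 | (5S)-4-[3,5-bis(benzyloxy)phenyl]-3-[4-(benzyloxy)phenyl]-5-methyl-2,5-dihydro-1,2-oxamagnesole (cyclic alkenylmagnesium alkoxide; the two aryl groups cis) | C[C@@H]1O[Mg]C(c2ccc(OCc3ccccc3)cc2)=C1c1cc(OCc2ccccc2)cc(OCc2ccccc2)c1 | intermediate (not isolated)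
7 | (2S,3E)-3-[3,5-bis(benzyloxy)phenyl]-4-[4-(benzyloxy)phenyl]but-3-en-2-ol | C[C@H](O)/C(=C/c1ccc(OCc2ccccc2)cc1)c1cc(OCc2ccccc2)cc(OCc2ccccc2)c1 | intermediate
8 | 3-(benzyloxy)-5-bromophenol | Oc1cc(Br)cc(OCc2ccccc2)c1 | starting material
9 | 1-(benzyloxy)-4-ethynylbenzene | C#Cc1ccc(OCc2ccccc2)cc1 | starting material
10 | 3-(benzyloxy)-5-{[4-(benzyloxy)phenyl]ethynyl}phenol | Oc1cc(OCc2ccccc2)cc(C#Cc2ccc(OCc3ccccc3)cc2)c1 | intermediate
11 | 1-(benzyloxy)-3-{[(2R,3E)-3-[3,5-bis(benzyloxy)phenyl]-4-[4-(benzyloxy)phenyl]but-3-en-2-yl]oxy}-5-{[4-(benzyloxy)phenyl]ethynyl}benzene | C[C@@H](Oc1cc(OCc2ccccc2)cc(C#Cc2ccc(OCc3ccccc3)cc2)c1)/C(=C/c1ccc(OCc2ccccc2)cc1)c1cc(OCc2ccccc2)cc(OCc2ccccc2)c1 | intermediate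
12 | 3-(benzyloxy)-5-{[4-(benzyloxy)phenyl]ethynyl}-6-{(2Z)-2-[3,5-bis(benzyloxy)phenyl]-1-[4-(benzyloxy)phenyl]but-2-en-1-yl}cyclohexa-2,4-dien-1-one (side-chain stereocentre as in 13; ring sp3 carbon transient) | O=C1C=C(OCc2ccccc2)C=C(C#Cc2ccc(OCc3ccccc3)cc2)C1[C@@H](c1ccc(OCc2ccccc2)cc1)/C(=C/C)c1cc(OCc2ccccc2)cc(OCc2ccccc2)c1 | intermediate (not isolated)
13 | 5-(benzyloxy)-3-{[4-(benzyloxy)phenyl]ethynyl}-2-{(1S,2Z)-2-[3,5-bis(benzyloxy)phenyl]-1-[4-(benzyloxy)phenyl]but-2-en-1-yl}phenol | Oc1cc(OCc2ccccc2)cc(C#Cc2ccc(OCc3ccccc3)cc2)c1[C@@H](c1ccc(OCc2ccccc2)cc1)/C(=C/C)c1cc(OCc2ccccc2)cc(OCc2ccccc2)c1 | intermediate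
14 | 1,5-bis(benzyloxy)-3-{[4-(benzyloxy)phenyl]ethynyl}-2-{(1S,2Z)-2-[3,5-bis(benzyloxy)phenyl]-1-[4-(benzyloxy)phenyl]but-2-en-1-yl}benzene | c1ccccc1COc1cc(OCc2ccccc2)cc(C#Cc2ccc(OCc3ccccc3)cc2)c1[C@@H](c1ccc(OCc2ccccc2)cc1)/C(=C/C)c1cc(OCc2ccccc2)cc(OCc2ccccc2)c1 | intermediate
15 | secondary ozonide of 14: 3-methyl-5-[3,5-bis(benzyloxy)phenyl]-5-{(R)-[2,4-bis(benzyloxy)-6-{[4-(benzyloxy)phenyl]ethynyl}phenyl][4-(benzyloxy)phenyl]methyl}-1,2,4-trioxolane (ring stereocentres undefined) | CC1OC(OO1)(c1cc(OCc2ccccc2)cc(OCc2ccccc2)c1)[C@H](c1ccc(OCc2ccccc2)cc1)c1c(OCc2ccccc2)cc(OCc2ccccc2)cc1C#Cc1ccc(OCc2ccccc2)cc1 | intermediate (not isolated)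
16 | (2R)-2-[2,4-bis(benzyloxy)-6-{[4-(benzyloxy)phenyl]ethynyl}phenyl]-1-[3,5-bis(benzyloxy)phenyl]-2-[4-(benzyloxy)phenyl]ethan-1-one | O=C(c1cc(OCc2ccccc2)cc(OCc2ccccc2)c1)[C@H](c1ccc(OCc2ccccc2)cc1)c1c(OCc2ccccc2)cc(OCc2ccccc2)cc1C#Cc1ccc(OCc2ccccc2)cc1 | intermediate
17 | oxetene cycloadduct: 2H-oxete fused to the new five-membered ring (ketone O of 16 bonded to the former distal alkyne carbon bearing the 4-(benzyloxy)phenyl group, ketone C bonded to the proximal alkyne carbon; diarylmethine centre as in 16) | O1C(c2ccc(OCc3ccccc3)cc2)=C2c3cc(OCc4ccccc4)cc(OCc4ccccc4)c3[C@@H](c3ccc(OCc4ccccc4)cc3)C12c1cc(OCc2ccccc2)cc(OCc2ccccc2)c1 | intermediate (not isolated)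
18 | {(1S)-5,7-bis(benzyloxy)-2-[3,5-bis(benzyloxy)phenyl]-1-[4-(benzyloxy)phenyl]-1H-inden-3-yl}[4-(benzyloxy)phenyl]methanone | O=C(c1ccc(OCc2ccccc2)cc1)C1=C(c2cc(OCc3ccccc3)cc(OCc3ccccc3)c2)[C@H](c2ccc(OCc3ccccc3)cc2)c2c(OCc3ccccc3)cc(OCc3ccccc3)cc21 | intermediate
19 | (4-hydroxyphenyl)[(1R,2R,3R)-2-(3,5-dihydroxyphenyl)-4,6-dihydroxy-3-(4-hydroxyphenyl)-2,3-dihydro-1H-inden-1-yl]methanone (all-cis) | O=C(c1ccc(O)cc1)[C@H]1c2cc(O)cc(O)c2[C@@H](c2ccc(O)cc2)[C@H]1c1cc(O)cc(O)c1 | target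

**Step count and risks**
Total steps: 9. Longest linear sequence: 8 (steps 1, 2, 4, 5, 6, 7, 8, 9); step 3 is the convergent branch.

Most likely to fail, first: step 4. The oxyphosphonium of 7 can ionise to a 4-alkoxybenzyl-stabilised allyl cation, which would erode the ee or give the SN2′ ether. The fallback avoids the ether altogether; it sets out from 7 (with 10 as the aryl source) and comes back at 14, bypassing 11 to 13. Alcohol 7 is esterified (picolinic acid, DCC, DMAP, CH2Cl2) to (2S,3E)-3-[3,5-bis(benzyloxy)phenyl]-4-[4-(benzyloxy)phenyl]but-3-en-2-yl pyridine-2-carboxylate F1. Phenol 10 is benzylated (BnBr, K2CO3) to 1,3-bis(benzyloxy)-5-{[4-(benzyloxy)phenyl]ethynyl}benzene F2. F2 is iodinated with NIS in MeCN at the ring position between a benzyloxy group and the alkyne (ortho to one benzyloxy group, para to the other) to give 1,5-bis(benzyloxy)-2-iodo-3-{[4-(benzyloxy)phenyl]ethynyl}benzene F3. Iodine–magnesium exchange (iPrMgCl·LiCl, THF) gives (2,4-bis(benzyloxy)-6-{[4-(benzyloxy)phenyl]ethynyl}phenyl)magnesium chloride F4. CuBr·SMe2-mediated anti-SN2′ substitution of F1 by F4 delivers the aryl group to the benzylic alkene carbon anti to the chelating picolinate. This gives the same C3 configuration as inversion followed by the suprafacial Claisen shift, so the product is 14.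

Second: step 8. The hindered aryl ketone may be sluggish, silver may favour O-attack on the alkyne, and acid can slowly enolise 16 towards C3. The fallback sets out from 16 and comes back at 18. Ph3PAuNTf2-catalysed hydration of the alkyne in dioxane–H2O puts the new carbonyl next to the 4-(benzyloxy)phenyl group and gives (2R)-2-[2,4-bis(benzyloxy)-6-{2-[4-(benzyloxy)phenyl]-2-oxoethyl}phenyl]-1-[3,5-bis(benzyloxy)phenyl]-2-[4-(benzyloxy)phenyl]ethan-1-one F5. Soft enolisation of its unhindered ArCH2C(=O)Ar unit (TiCl4, Bu3N, CH2Cl2, −78 → 0 °C) triggers an intramolecular aldol condensation that closes the same C1=C2 bond.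

Third: step 9. The crowded tetrasubstituted alkene may resist Pd, or the ketone may be over-reduced while the benzyl ethers are being cleaved. The fallback sets out from 18 and comes back at 19, separating the two jobs. Homogeneous hydrogenation with [Ir(cod)(PCy3)(py)]PF6 (H2 50 atm, CH2Cl2, rt), which handles tetrasubstituted alkenes and leaves benzyl ethers and the ketone alone, adds H2 from the same less hindered face. This gives [4-(benzyloxy)phenyl]{(1R,2R,3R)-4,6-bis(benzyloxy)-2-[3,5-bis(benzyloxy)phenyl]-3-[4-(benzyloxy)phenyl]-2,3-dihydro-1H-inden-1-yl}methanone F6. Mild hydrogenolysis (H2 1 atm, Pd/C, EtOAc–MeOH, rt) then gives 19.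

**Further compounds**
F1 | step 4 | (2S,3E)-3-[3,5-bis(benzyloxy)phenyl]-4-[4-(benzyloxy)phenyl]but-3-en-2-yl pyridine-2-carboxylate | C[C@H](OC(=O)c1ccccn1)/C(=C/c1ccc(OCc2ccccc2)cc1)c1cc(OCc2ccccc2)cc(OCc2ccccc2)c1
F2 | step 4 | 1,3-bis(benzyloxy)-5-{[4-(benzyloxy)phenyl]ethynyl}benzene | c1ccccc1COc1cc(OCc2ccccc2)cc(C#Cc2ccc(OCc3ccccc3)cc2)c1
F3 | step 4 | 1,5-bis(benzyloxy)-2-iodo-3-{[4-(benzyloxy)phenyl]ethynyl}benzene | Ic1c(OCc2ccccc2)cc(OCc2ccccc2)cc1C#Cc1ccc(OCc2ccccc2)cc1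
F4 | step 4 | (2,4-bis(benzyloxy)-6-{[4-(benzyloxy)phenyl]ethynyl}phenyl)magnesium chloride | Cl[Mg]c1c(OCc2ccccc2)cc(OCc2ccccc2)cc1C#Cc1ccc(OCc2ccccc2)cc1
F5 | step 8 | (2R)-2-[2,4-bis(benzyloxy)-6-{2-[4-(benzyloxy)phenyl]-2-oxoethyl}phenyl]-1-[3,5-bis(benzyloxy)phenyl]-2-[4-(benzyloxy)phenyl]ethan-1-one | O=C(c1cc(OCc2ccccc2)cc(OCc2ccccc2)c1)[C@H](c1ccc(OCc2ccccc2)cc1)c1c(OCc2ccccc2)cc(OCc2ccccc2)cc1CC(=O)c1ccc(OCc2ccccc2)cc1
F6 | step 9 | [4-(benzyloxy)phenyl]{(1R,2R,3R)-4,6-bis(benzyloxy)-2-[3,5-bis(benzyloxy)phenyl]-3-[4-(benzyloxy)phenyl]-2,3-dihydro-1H-inden-1-yl}methanone | O=C(c1ccc(OCc2ccccc2)cc1)[C@H]1c2cc(OCc3ccccc3)cc(OCc3ccccc3)c2[C@@H](c2ccc(OCc3ccccc3)cc2)[C@H]1c1cc(OCc2ccccc2)cc(OCc2ccccc2)c1
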